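**Plan**

- Cuts, in order: the four MOM ethers; C2–C1' (ring B taken off a flat 6-geranyl-5,7-bis(MOM-oxy)chromone); O1–C2 and C3–C4 of ring C (an ynone from a salicylaldehyde and an ethynyl unit); C4–C4a (the formyl carbon); last C6–C1'' (the geranyl bond).
- Forward: ring A is phloroglucinol, masked as a mono-silyl bis-MOM ether and geranylated at the carbon between the two MOM-bearing oxygens. Desilylation, ortho-formylation, ethynylation, oxidation and amine-mediated 6-endo closure then build ring C as a chromone. Ring B, from 5-bromoresorcinol as a boronic acid, is joined last.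
- Enabling feature: C2 is the only stereocentre; it is benzylic, β to the C4 carbonyl and carries ring B, so C2–C1' maps onto conjugate arylation of the chromone C2=C3. The geranyl carbon C6 lies para to C8a–O1 between O5 and O7, so a mirror-symmetric phenol with two equivalent ortho C–H positions can only lead to the 6-geranyl series.
- Stereochemistry: C2 (S) comes from the chiral bisphosphine on monovalent rhodium in the arylation; the E alkene comes unchanged from geranyl bromide; the endgame is acid-only so that C2 is not scrambled through the chalcone.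

Key step: step 11

Abbreviations: geranyl = (2E)-3,7-dimethylocta-2,6-dien-1-yl; MOM = methoxymethyl; TIPS = triisopropylsilyl; (S)-MeO-F12-BIPHEP = (S)-2,2'-bis[bis(3,4,5-trifluorophenyl)phosphino]-6,6'-dimethoxy-1,1'-biphenyl.

Assumption: by analogy with the arylation of cyclic enones, the (S)-configured biaryl bisphosphine is taken to deliver the aryl group to the enantioface that gives 2S; if a model run shows the opposite sense, the (R)-ligand is used instead.

**Route**

Step 1
Reactants: 1 phloroglucinol (anhydrous, threefold excess)
Product: 2 5-(triisopropylsilyloxy)benzene-1,3-diol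
Conditions: TIPSCl (1.0 equiv), imidazole, DMF, 0 °C to rt; excess 1 removed by aqueous wash
Reagents that add atoms: triisopropylsilyl chloride, CC(C)[Si](Cl)(C(C)C)C(C)C
Why: Silylation of a phenol with a bulky chlorosilane and imidazole, in which the excess of the cheap, water-soluble triol biases the statistical outcome towards the mono-ether.

Step 2
Reactants: 2 5-(triisopropylsilyloxy)benzene-1,3-diol
Product: 3 1-(triisopropylsilyloxy)-3,5-bis(methoxymethoxy)benzene
Conditions: MOMCl (2.6 equiv), i-Pr2NEt, CH2Cl2, 0 °C to rt
Reagents that add atoms: chloromethyl methyl ether, COCCl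
Why: Williamson-type O-alkylation of the two remaining phenols under amine base, which leaves the hindered aryl silyl ether in place and avoids alkoxide-driven silyl transfer.

Step 3
Reactants: 3 1-(triisopropylsilyloxy)-3,5-bis(methoxymethoxy)benzene; 4 geranyl bromide
Product: 7 4-geranyl-3,5-bis(methoxymethoxy)phenyl triisopropylsilyl ether, via aryllithium 5 (not isolated), via arylcopper 6 (not isolated)
Conditions: n-BuLi, THF, 0 °C; CuI, −78 to −30 °C; then 4, −78 °C to rt
Reagents that add atoms: none
Why: Directed ortho-metalation at the C–H flanked by both MOM ethers (the bulky silyloxy group does not direct), then lithium-to-copper transmetalation and SN2 allylation at the unhindered α-carbon of the primary allylic bromide, which keeps the E alkene and avoids the SN2' path to a quaternary carbon.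

Step 4
Reactants: 7 4-geranyl-3,5-bis(methoxymethoxy)phenyl triisopropylsilyl ether
Product: 8 4-geranyl-3,5-bis(methoxymethoxy)phenol
Conditions: TBAF, AcOH (1:1), THF, 0 °C to rt
Reagents that add atoms: none
Why: Fluoride-driven desilylation of an aryl silyl ether, buffered with acetic acid so that the electron-rich phenol is released in neutral form while the MOM ethers and the alkenes stay inert.

Step 5
Reactants: 8 4-geranyl-3,5-bis(methoxymethoxy)phenol; 9 paraformaldehyde
Product: 11 3-geranyl-6-hydroxy-2,4-bis(methoxymethoxy)benzaldehyde, via salicyl alcohol 10 (not isolated)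
Conditions: MgCl2 (anhydrous), Et3N, (CH2O)n, THF, reflux; cold 5% citric acid work-up
Reagents that add atoms: none
Why: Magnesium-mediated ortho-formylation of a phenol (Casnati–Skattebøl reaction), in which the magnesium phenoxide takes formaldehyde at an ortho carbon and a second formaldehyde oxidises the salicyl alcohol by hydride transfer; the two ortho carbons are equivalent by symmetry and the para carbon is blocked by the geranyl group, so only one aldehyde can form.

Step 6
Reactants: 11 3-geranyl-6-hydroxy-2,4-bis(methoxymethoxy)benzaldehyde; 12 ethynylmagnesium bromide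
Product: 13 2-(1-hydroxyprop-2-yn-1-yl)-4-geranyl-3,5-bis(methoxymethoxy)phenol (racemic)
Conditions: 12 (3 equiv), THF, 0 °C to rt; pH 7 phosphate buffer
Reagents that add atoms: none
Why: Grignard 1,2-addition to the aldehyde after the first equivalent has deprotonated the phenol; the carbinol centre forms as a racemate and is removed in the next step.

Step 7
Reactants: 13 2-(1-hydroxyprop-2-yn-1-yl)-4-geranyl-3,5-bis(methoxymethoxy)phenol
Product: 14 1-[3-geranyl-6-hydroxy-2,4-bis(methoxymethoxy)phenyl]prop-2-yn-1-one
Conditions: activated MnO2 (excess), CH2Cl2, rt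
Reagents that add atoms: none
Why: MnO2 oxidation, selective for the benzylic and propargylic alcohol, which leaves the phenol, the MOM ethers and the isolated alkenes untouched.

Step 8
Reactants: 14 1-[3-geranyl-6-hydroxy-2,4-bis(methoxymethoxy)phenyl]prop-2-yn-1-one
Product: 16 6-geranyl-5,7-bis(methoxymethoxy)-4H-chromen-4-one, via enaminone 15 (not isolated)
Conditions: Et2NH, EtOH, rt to 60 °C
Reagents that add atoms: none
Why: Aza-Michael addition of the secondary amine to the terminal ynone gives the E-enaminone, and the only free phenol then closes ring C by 6-endo oxa-Michael addition at the β-carbon with loss of the amine (addition–elimination), which avoids the 5-exo closure to a benzofuranone.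

Step 9
Reactants: 17 5-bromoresorcinol
Product: 18 1-bromo-3,5-bis(methoxymethoxy)benzene
Conditions: MOMCl (2.6 equiv), i-Pr2NEt, CH2Cl2, 0 °C to rt
Reagents that add atoms: chloromethyl methyl ether, COCCl
Why: Williamson-type O-alkylation of both phenols, giving a ring B precursor whose protecting groups match those of ring A and fall in the same final operation.

Step 10
Reactants: 18 1-bromo-3,5-bis(methoxymethoxy)benzene
Product: 21 3,5-bis(methoxymethoxy)phenylboronic acid, via aryllithium 19 (not isolated), via lithium triisopropoxyborate 20 (not isolated)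
Conditions: n-BuLi, THF, −78 °C; B(Oi-Pr)3, −78 °C to rt; H2O, AcOH to pH 6
Reagents that add atoms: triisopropyl borate, CC(C)OB(OC(C)C)OC(C)C; water, O
Why: Bromine–lithium exchange at −78 °C outruns ortho-lithiation next to the MOM ethers, and borylation of the aryllithium followed by hydrolysis of the ate complex near pH 6 spares the acetals.

Step 11
Reactants: 16 6-geranyl-5,7-bis(methoxymethoxy)-4H-chromen-4-one; 21 3,5-bis(methoxymethoxy)phenylboronic acid (2.5 equiv)
Product: 22 (2S)-6-geranyl-5,7,3',5'-tetrakis(methoxymethoxy)flavanone
Conditions: [Rh(OH)((S)-MeO-F12-BIPHEP)]2 (1.5 mol%, preformed from [RhCl(C2H4)2]2, the ligand and KOH), toluene/H2O 10:1, 30 °C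
Reagents that add atoms: none
Why: The hydroxo complex of monovalent rhodium takes the aryl group from boron by transmetalation, the aryl–rhodium species adds across C2=C3 of the chromone with the aryl group going to C2, and water protonates the resulting oxa-π-allyl rhodium enolate to release the flavanone and return Rh–OH. The closest known reaction type is the Hayashi–Miyaura asymmetric 1,4-addition of arylboronic acids to enones, which is established for chromones as a route to flavanones. No ring closes here: rings A and C are already in place and the step forms only the C2–C1' bond that attaches ring B. The one new stereocentre, C2, is set by the chiral bisphosphine on rhodium, which lets the flat, achiral chromone bind through one enantioface only, the (S)-ligand being expected to give 2S. The step needs enantioface selectivity, 1,4- over 1,2-addition and a product that neither ring-opens nor is arylated a second time; the vinylogous-ester polarisation and the unsubstituted C2 secure the regiochemistry, the MOM cap on O5 removes the chelating phenol that would favour opening to a chalcone, the medium holds no free base, and the remote trisubstituted alkenes do not insert into the aryl–rhodium bond.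

Step 12
Reactants: 22 (2S)-6-geranyl-5,7,3',5'-tetrakis(methoxymethoxy)flavanone
Product: 23 Schizolaenone C
Conditions: HCl (about 1 M) in MeOH/THF, 0 °C to rt
Reagents that add atoms: none
Why: Acid-catalysed transacetalisation of the four MOM ethers to dimethoxymethane in methanol, run dilute and at or below room temperature so that the trisubstituted alkenes are not protonated and, with no base present, C2 cannot racemise by retro-oxa-Michael opening.

**Compound list**

1 | phloroglucinol (benzene-1,3,5-triol) | Oc1cc(O)cc(O)c1 | starting material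
2 | 5-(triisopropylsilyloxy)benzene-1,3-diol | CC(C)[Si](Oc1cc(O)cc(O)c1)(C(C)C)C(C)C | intermediate
3 | 1-(triisopropylsilyloxy)-3,5-bis(methoxymethoxy)benzene | COCOc1cc(OCOC)cc(O[Si](C(C)C)(C(C)C)C(C)C)c1 | intermediate
4 | geranyl bromide ((2E)-1-bromo-3,7-dimethylocta-2,6-diene) | CC(C)=CCC/C(C)=C/CBr | starting material
5 | 2,6-bis(methoxymethoxy)-4-(triisopropylsilyloxy)phenyllithium (not isolated) | [Li]c1c(OCOC)cc(O[Si](C(C)C)(C(C)C)C(C)C)cc1OCOC | intermediate
6 | 2,6-bis(methoxymethoxy)-4-(triisopropylsilyloxy)phenylcopper (not isolated) | [Cu]c1c(OCOC)cc(O[Si](C(C)C)(C(C)C)C(C)C)cc1OCOC | intermediate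
7 | 4-geranyl-3,5-bis(methoxymethoxy)phenyl triisopropylsilyl ether | CC(C)=CCC/C(C)=C/Cc1c(OCOC)cc(O[Si](C(C)C)(C(C)C)C(C)C)cc1OCOC | intermediate
8 | 4-geranyl-3,5-bis(methoxymethoxy)phenol | CC(C)=CCC/C(C)=C/Cc1c(OCOC)cc(O)cc1OCOC | intermediate
9 | paraformaldehyde (formaldehyde unit) | C=O | starting material
10 | 2-(hydroxymethyl)-4-geranyl-3,5-bis(methoxymethoxy)phenol (as its magnesium salt, not isolated) | CC(C)=CCC/C(C)=C/Cc1c(OCOC)cc(O)c(CO)c1OCOC | intermediate
11 | 3-geranyl-6-hydroxy-2,4-bis(methoxymethoxy)benzaldehyde | CC(C)=CCC/C(C)=C/Cc1c(OCOC)cc(O)c(C=O)c1OCOC | intermediate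
12 | ethynylmagnesium bromide | C#C[Mg]Br | starting material
13 | 2-(1-hydroxyprop-2-yn-1-yl)-4-geranyl-3,5-bis(methoxymethoxy)phenol (racemic) | CC(C)=CCC/C(C)=C/Cc1c(OCOC)cc(O)c(C(O)C#C)c1OCOC | intermediate
14 | 1-[3-geranyl-6-hydroxy-2,4-bis(methoxymethoxy)phenyl]prop-2-yn-1-one | CC(C)=CCC/C(C)=C/Cc1c(OCOC)cc(O)c(C(=O)C#C)c1OCOC | intermediate
15 | (E)-3-(diethylamino)-1-[3-geranyl-6-hydroxy-2,4-bis(methoxymethoxy)phenyl]prop-2-en-1-one (not isolated) | CC(C)=CCC/C(C)=C/Cc1c(OCOC)cc(O)c(C(=O)/C=C/N(CC)CC)c1OCOC | intermediate
16 | 6-geranyl-5,7-bis(methoxymethoxy)-4H-chromen-4-one | CC(C)=CCC/C(C)=C/Cc1c(OCOC)cc2occc(=O)c2c1OCOC | intermediate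
17 | 5-bromoresorcinol (5-bromobenzene-1,3-diol) | Oc1cc(O)cc(Br)c1 | starting material
18 | 1-bromo-3,5-bis(methoxymethoxy)benzene | COCOc1cc(OCOC)cc(Br)c1 | intermediate
19 | 3,5-bis(methoxymethoxy)phenyllithium (not isolated) | [Li]c1cc(OCOC)cc(OCOC)c1 | intermediate
20 | lithium [3,5-bis(methoxymethoxy)phenyl]triisopropoxyborate (not isolated) | [Li+].CC(C)O[B-](OC(C)C)(OC(C)C)c1cc(OCOC)cc(OCOC)c1 | intermediate
21 | 3,5-bis(methoxymethoxy)phenylboronic acid | COCOc1cc(OCOC)cc(B(O)O)c1 | intermediate
22 | (2S)-6-geranyl-5,7,3',5'-tetrakis(methoxymethoxy)flavanone | CC(C)=CCC/C(C)=C/Cc1c(OCOC)cc2c(c1OCOC)C(=O)C[C@@H](c1cc(OCOC)cc(OCOC)c1)O2 | intermediate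
23 | Schizolaenone C, (2S)-6-geranyl-5,7,3',5'-tetrahydroxyflavanone | CC(C)=CCC/C(C)=C/Cc1c(O)cc2c(c1O)C(=O)C[C@@H](c1cc(O)cc(O)c1)O2 | target

**Count**

Total steps: 12. Longest linear sequence: 10 steps (steps 1 to 8, then 11 and 12); the ring B branch (steps 9 and 10) joins at step 11.

**Steps most likely to fail**

Step 11. Enantioface discrimination may be poor, or insertion into the electron-rich 5,7-dioxygenated chromone may be slow enough that protodeboronation of the aryl donor and a second, 1,2-arylation of the product compete. The fallback gives up catalyst control and sets out from 16 and 21. The achiral, more active [Rh(OH)(cod)]2 (cod = 1,5-cyclooctadiene) in dioxane/H2O should form the same C2–C1' bond and give the racemic tetra-MOM flavanone F1. Preparative HPLC on a cellulose tris(3,5-dimethylphenylcarbamate) phase then supplies the 2S enantiomer, which is compound 22, where the route is rejoined. The 2R antipode is returned to the racemate with catalytic DBU in toluene, by reversible opening to the 2'-hydroxychalcone F2 and re-closure, and is recycled.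

Step 12. Protic acid may protonate the trisubstituted alkenes and drive cyclisation of the chain onto the flanking O5 or O7 phenol, or the less labile MOM ethers may cleave too slowly and tempt harsher acid. The fallback sets out from 22 and replaces Brønsted-acid solvolysis by a non-protic silyl transfer. TMSOTf with 2,2'-bipyridyl in CH2Cl2 at 0 °C should convert the four aryl MOM ethers into aryl trimethylsilyl ethers, giving the tetrakis(trimethylsilyl) ether F3, while the methoxymethyl groups leave as a bipyridinium salt. Addition of water then hydrolyses the silyl ethers near neutral pH and the route is rejoined at 23.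

Step 5. The ortho-hydroxymethyl intermediate may lose water to an ortho-quinone methide that is trapped by a second phenol (methylene-bridged dimer formation), or MgCl2 at reflux may strip a MOM ether. The fallback sets out from 7, before desilylation, and brings in the formyl carbon by directed ortho-metalation. sec-BuLi/TMEDA in THF at −78 °C should lithiate one of the two equivalent ring C–H positions next to a MOM ether to give the aryllithium F4; the TIPS group is chosen because it resists oxygen-to-carbon silyl migration at this temperature. Quenching with DMF gives 3-geranyl-2,4-bis(methoxymethoxy)-6-(triisopropylsilyloxy)benzaldehyde F5. TBAF/AcOH in THF then removes the silyl group and the route is rejoined at 11, bypassing phenol 8.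

**Further compounds**

F1 | step 11 | racemic 6-geranyl-5,7,3',5'-tetrakis(methoxymethoxy)flavanone | CC(C)=CCC/C(C)=C/Cc1c(OCOC)cc2c(c1OCOC)C(=O)CC(c1cc(OCOC)cc(OCOC)c1)O2
F2 | step 11 | (E)-1-[3-geranyl-6-hydroxy-2,4-bis(methoxymethoxy)phenyl]-3-[3,5-bis(methoxymethoxy)phenyl]prop-2-en-1-one | CC(C)=CCC/C(C)=C/Cc1c(OCOC)cc(O)c(C(=O)/C=C/c2cc(OCOC)cc(OCOC)c2)c1OCOC
F3 | step 12 | (2S)-6-geranyl-5,7,3',5'-tetrakis(trimethylsilyloxy)flavanone | CC(C)=CCC/C(C)=C/Cc1c(O[Si](C)(C)C)cc2c(c1O[Si](C)(C)C)C(=O)C[C@@H](c1cc(O[Si](C)(C)C)cc(O[Si](C)(C)C)c1)O2
F4 | step 5 | 3-geranyl-2,4-bis(methoxymethoxy)-6-(triisopropylsilyloxy)phenyllithium | CC(C)=CCC/C(C)=C/Cc1c(OCOC)cc(O[Si](C(C)C)(C(C)C)C(C)C)c([Li])c1OCOC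
F5 | step 5 | 3-geranyl-2,4-bis(methoxymethoxy)-6-(triisopropylsilyloxy)benzaldehyde | CC(C)=CCC/C(C)=C/Cc1c(OCOC)cc(O[Si](C(C)C)(C(C)C)C(C)C)c(C=O)c1OCOC
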